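**Retrosynthetic overview**

- The strategy rests on the single tetrahydrofuran ring (O1, C2 with the 3,4-dimethoxyphenyl group, C3, C4, C5 with the 3,4,5-trimethoxyphenyl group): the C3–C4 bond joins the two methyl-bearing carbons, and each of them is β to O1.
- Cutting C3–C4 gives a 3-oxahex-5-enyl radical on a bis-benzylic ether: a C4 radical (from a phenylselanyl group) and a vinyl group on C2, whose terminal CH2 becomes the C3 methyl group.
- The C2–O1 bond of this ether is cut to a 3,4-dimethoxycinnamyl carbonate and a selanyl alcohol; a branched-selective, ligand-controlled Ir allylic etherification sets C2.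
- C5 is set by Corey–Bakshi–Shibata reduction of the α-selanyl ketone, which comes from enolate selenenylation of the propiophenone.
- The tetrahydrofuran ring is the only ring and is formed last, in the radical step.

Key step: step 5

Assumption: the (Sa,Sc,Sc) phosphoramidite is taken to give the S-configured branched ether at C2, as expected for O-nucleophiles with cinnamyl carbonates; if the sense proves opposite, the mirror-image ligand is used.

**Route**

Step 1
Reactants: 1 1-(3,4,5-trimethoxyphenyl)propan-1-one; 2 phenylselenyl chloride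
Product: 4 2-(phenylselanyl)-1-(3,4,5-trimethoxyphenyl)propan-1-one (racemic), via lithium enolate 3 (not isolated)
Conditions: LiN(i-Pr)2 (1.05 equiv), THF, −78 °C; then 2, −78 °C
Reagents that add atoms: none
Why: Enolate α-selenenylation, in which kinetic deprotonation gives the lithium enolate and PhSeCl attacks it at carbon; the new C–Se centre is racemic, which does no harm because this carbon later becomes a planar radical.

Step 2
Reactants: 4 2-(phenylselanyl)-1-(3,4,5-trimethoxyphenyl)propan-1-one
Product: 5 (1S)-2-(phenylselanyl)-1-(3,4,5-trimethoxyphenyl)propan-1-ol (both C2 epimers)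
Conditions: (S)-2-methyl-CBS-oxazaborolidine [(S)-1-methyl-3,3-diphenyltetrahydro-1H,3H-pyrrolo[1,2-c][1,3,2]oxazaborole] (20 mol %), BH3·SMe2, THF, −20 °C; MeOH, then aq. NH4Cl
Reagents that add atoms: none
Why: Corey–Bakshi–Shibata reduction, in which the oxazaborolidine–borane complex binds the carbonyl oxygen anti to the aryl group and delivers hydride to the face that gives the (R)-1-arylethanol-type carbinol (1S here, because the selenium-bearing carbon outranks the aryl group), so the future C5 centre is set by the catalyst in both C2 epimers while the C–Se bond is inert to borane.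

Step 3
Reactants: 6 (E)-3-(3,4-dimethoxyphenyl)prop-2-en-1-ol
Product: 7 tert-butyl (E)-3-(3,4-dimethoxyphenyl)prop-2-en-1-yl carbonate
Conditions: Boc2O, Bu4NHSO4 (cat.), 30% aq. NaOH, CH2Cl2, 0 °C to rt
Reagents that add atoms: di-tert-butyl dicarbonate, CC(C)(C)OC(=O)OC(=O)OC(C)(C)C
Why: Phase-transfer O-acylation of a primary allylic alcohol, which forms no stereocentre, leaves the E alkene untouched, and gives a leaving group whose tert-butoxide by-product is too hindered to compete as a nucleophile in step 4.

Step 4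
Reactants: 5 (1S)-2-(phenylselanyl)-1-(3,4,5-trimethoxyphenyl)propan-1-ol; 7 tert-butyl (E)-3-(3,4-dimethoxyphenyl)prop-2-en-1-yl carbonate
Product: 10 4-[(1S)-1-{[(1S)-2-(phenylselanyl)-1-(3,4,5-trimethoxyphenyl)propyl]oxy}prop-2-en-1-yl]-1,2-dimethoxybenzene (both epimers at the selenium-bearing carbon), via lithium alkoxide 8 (not isolated), via copper alkoxide 9 (not isolated)
Conditions: 5 (1.3 equiv), LiN(SiMe3)2, THF, 0 °C; CuI, rt; then 7, [Ir(cod)Cl]2 (2 mol %), (Sa,Sc,Sc)-(1,1'-binaphthalene-2,2'-diyl) N,N-bis(1-phenylethyl)phosphoramidite (4 mol %), THF, rt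
Reagents that add atoms: none
Why: Ir-catalysed asymmetric allylic etherification with an aliphatic copper alkoxide, in which the Ir–phosphoramidite allyl complex from 7 is attacked by the alkoxide oxygen at its aryl-bearing terminus to give the branched ether with C2 (S) set by the ligand, while the carbinol centre (future C5) reacts through oxygen and keeps its configuration and the mild alkoxide of monovalent copper does not disturb the selenide.

Step 5
Reactants: 10 4-[(1S)-1-{[(1S)-2-(phenylselanyl)-1-(3,4,5-trimethoxyphenyl)propyl]oxy}prop-2-en-1-yl]-1,2-dimethoxybenzene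
Product: 11 (2S,3S,4R,5R)-2-(3,4-dimethoxyphenyl)-3,4-dimethyl-5-(3,4,5-trimethoxyphenyl)tetrahydrofuran (the target)
Conditions: Bu3SnH (1.3 equiv) and azobisisobutyronitrile (0.2 equiv) by syringe pump over 4 h, degassed PhH (0.01 M), 80 °C; chromatography
Reagents that add atoms: none
Why: The tributyltin radical abstracts the phenylselanyl group from either epimer of 10 to give the same secondary C4 radical, which adds to the internal carbon of the vinyl group on C2 and forms the C3–C4 bond; the exocyclic primary radical then takes hydrogen from Bu3SnH and becomes the C3 methyl group, as in the known tin hydride cyclisations of β-halo or β-selanyl alkyl allyl ethers to 3,4-disubstituted tetrahydrofurans. The tetrahydrofuran ring closes in the 5-exo-trig mode, which for a 3-oxahex-5-enyl radical is kinetically far ahead of 6-endo closure. C3 is controlled by the C2 centre: in the chair-like transition state both aryl groups sit pseudo-equatorial, which is possible because steps 2 and 4 placed the two benzylic centres cis, and the forming C3–CH2 bond then lies trans to both aryl groups. C4 is controlled by the C5 centre: the methyl group on the radical carbon turns away from the neighbouring C5 aryl group (4,5-trans), the same orientation that 1-substituted hexenyl radicals prefer, so the two methyl groups end cis. The step needs ring closure to outrun hydrogen transfer to the open-chain radical and the 1,2-aryl (neophyl) shift; slow addition of Bu3SnH at high dilution secures the first and the inherent slowness of the aryl shift the second. Minor diastereomers are expected and should be removed by chromatography.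

**Compound list**

1 | 1-(3,4,5-trimethoxyphenyl)propan-1-one | CCC(=O)c1cc(OC)c(OC)c(OC)c1 | starting material
2 | phenylselenyl chloride | Cl[Se]c1ccccc1 | starting material
3 | lithium (Z)-1-(3,4,5-trimethoxyphenyl)prop-1-en-1-olate | C/C=C(\O[Li])c1cc(OC)c(OC)c(OC)c1 | intermediate
4 | 2-(phenylselanyl)-1-(3,4,5-trimethoxyphenyl)propan-1-one (racemic) | CC([Se]c1ccccc1)C(=O)c1cc(OC)c(OC)c(OC)c1 | intermediate
5 | (1S)-2-(phenylselanyl)-1-(3,4,5-trimethoxyphenyl)propan-1-ol (both C2 epimers) | CC([Se]c1ccccc1)[C@@H](O)c1cc(OC)c(OC)c(OC)c1 | intermediate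
6 | (E)-3-(3,4-dimethoxyphenyl)prop-2-en-1-ol | COc1ccc(/C=C/CO)cc1OC | starting material
7 | tert-butyl (E)-3-(3,4-dimethoxyphenyl)prop-2-en-1-yl carbonate | COc1ccc(/C=C/COC(=O)OC(C)(C)C)cc1OC | intermediate
8 | lithium (1S)-2-(phenylselanyl)-1-(3,4,5-trimethoxyphenyl)propan-1-olate | CC([Se]c1ccccc1)[C@@H](O[Li])c1cc(OC)c(OC)c(OC)c1 | intermediate
9 | [(1S)-2-(phenylselanyl)-1-(3,4,5-trimethoxyphenyl)propoxy]copper (alkoxide of monovalent copper) | CC([Se]c1ccccc1)[C@@H](O[Cu])c1cc(OC)c(OC)c(OC)c1 | intermediate
10 | 4-[(1S)-1-{[(1S)-2-(phenylselanyl)-1-(3,4,5-trimethoxyphenyl)propyl]oxy}prop-2-en-1-yl]-1,2-dimethoxybenzene (both epimers at the selenium-bearing carbon) | COc1ccc([C@H](C=C)O[C@@H](c2cc(OC)c(OC)c(OC)c2)C(C)[Se]c2ccccc2)cc1OC | intermediate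
11 | (2S,3S,4R,5R)-2-(3,4-dimethoxyphenyl)-3,4-dimethyl-5-(3,4,5-trimethoxyphenyl)tetrahydrofuran | COc1ccc([C@H]2O[C@@H](c3cc(OC)c(OC)c(OC)c3)[C@H](C)[C@@H]2C)cc1OC | target

**Step count**

Total steps: 5. Longest linear sequence: 4 (steps 1, 2, 4, 5).

**Steps most likely to fail**

1. Step 5 (radical ring closure). Hydrogen transfer to the open-chain C4 radical may compete with closure, and the C4 methyl group may be placed with too little facial bias.
 - The fallback sets out from 10 and comes back at 11.
 - Oxidation of 10 with mCPBA (CH2Cl2, −78 °C) gives the selenoxide 4-[(1S)-1-{[(1S)-2-(phenylseleninyl)-1-(3,4,5-trimethoxyphenyl)propyl]oxy}prop-2-en-1-yl]-1,2-dimethoxybenzene F1. On warming with i-Pr2NH it eliminates away from the oxygen-bearing carbon to the diene 5-[(1R)-1-{[(1S)-1-(3,4-dimethoxyphenyl)prop-2-en-1-yl]oxy}prop-2-en-1-yl]-1,2,3-trimethoxybenzene F2.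
 - Thiophenol with azobisisobutyronitrile (PhH, 80 °C, slow addition) adds a phenylthiyl radical to either terminal CH2. The resulting C4 or C3 radical closes 5-exo onto the other vinyl group and takes hydrogen from the thiol. The C3–C4 bond is still formed by radical closure, but the radical carbon now carries the larger CH2SPh group and the chain carrier is different.
 - Both regioisomers, (2S,3S,4R,5R)-2-(3,4-dimethoxyphenyl)-3-methyl-4-[(phenylsulfanyl)methyl]-5-(3,4,5-trimethoxyphenyl)tetrahydrofuran F3 and (2S,3S,4R,5R)-2-(3,4-dimethoxyphenyl)-4-methyl-3-[(phenylsulfanyl)methyl]-5-(3,4,5-trimethoxyphenyl)tetrahydrofuran F4, should give 11 on desulfurisation with deactivated Raney nickel (Ni) in EtOH at rt.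

2. Step 4 (allylic etherification). The hindered selanyl alkoxide may attack the allyl complex slowly, the selenide may bind iridium, and the electron-rich allyl complex may leak to the linear ether or lose facial control.
 - The fallback forms the C5–O1 bond instead of the C2–O1 bond; it sets out from 1 and 7 and comes back at 10.
 - NaBH4 (MeOH) reduces 1 to 1-(3,4,5-trimethoxyphenyl)propan-1-ol F5, and TsOH-catalysed dehydration (toluene, reflux) gives (E)-1,2,3-trimethoxy-5-(prop-1-en-1-yl)benzene F6.
 - Carbonate 7 reacts with Et3SiOK under the same [Ir(cod)Cl]2/phosphoramidite catalyst to give triethyl{[(1S)-1-(3,4-dimethoxyphenyl)prop-2-en-1-yl]oxy}silane F7, and Bu4NF gives (S)-1-(3,4-dimethoxyphenyl)prop-2-en-1-ol F8.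
 - Alkoxyselenenylation of F6 with PhSeOSO2CF3 (from 2 and AgOSO2CF3, CH2Cl2, −78 °C, 2,6-di-tert-butylpyridine) in the presence of F8 opens the seleniranium ion at the benzylic carbon anti to selenium. This should give 10 as its (1S,2R) epimer together with 4-[(1S)-1-{[(1R,2S)-2-(phenylselanyl)-1-(3,4,5-trimethoxyphenyl)propyl]oxy}prop-2-en-1-yl]-1,2-dimethoxybenzene F9.
 - In this variant C5 is not set by a reagent; 10 is obtained by chromatographic separation from F9.

3. Step 2 (asymmetric reduction). Both flanks of the carbonyl group are bulky, so the oxazaborolidine may discriminate the faces poorly, and one enantiomer of the racemic ketone may be a mismatched case.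
 - The fallback sets out from 4 and comes back at 5.
 - NaBH4 (MeOH, 0 °C) reduces 4 to racemic 2-(phenylselanyl)-1-(3,4,5-trimethoxyphenyl)propan-1-ol F10 (all four stereoisomers).
 - Acylative kinetic resolution with propionic anhydride, i-Pr2NEt and the benzotetramisole enantiomer that acylates the (1R)-alcohols (expected to be (S)-benzotetramisole, by analogy with 1-arylalkanols) in CHCl3 at 0 °C converts these to (1R)-2-(phenylselanyl)-1-(3,4,5-trimethoxyphenyl)propyl propanoate F11 and leaves 5, which is separated by chromatography.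
 - Running the acylation past half conversion should raise the enantiomeric purity of the recovered 5.

**Further compounds**

F1 | step 5 | 4-[(1S)-1-{[(1S)-2-(phenylseleninyl)-1-(3,4,5-trimethoxyphenyl)propyl]oxy}prop-2-en-1-yl]-1,2-dimethoxybenzene | COc1ccc([C@H](C=C)O[C@@H](c2cc(OC)c(OC)c(OC)c2)C(C)[Se](=O)c2ccccc2)cc1OC
F2 | step 5 | 5-[(1R)-1-{[(1S)-1-(3,4-dimethoxyphenyl)prop-2-en-1-yl]oxy}prop-2-en-1-yl]-1,2,3-trimethoxybenzene | COc1ccc([C@H](C=C)O[C@@H](c2cc(OC)c(OC)c(OC)c2)C=C)cc1OC
F3 | step 5 | (2S,3S,4R,5R)-2-(3,4-dimethoxyphenyl)-3-methyl-4-[(phenylsulfanyl)methyl]-5-(3,4,5-trimethoxyphenyl)tetrahydrofuran | COc1ccc([C@H]2O[C@@H](c3cc(OC)c(OC)c(OC)c3)[C@H](CSc3ccccc3)[C@@H]2C)cc1OC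
F4 | step 5 | (2S,3S,4R,5R)-2-(3,4-dimethoxyphenyl)-4-methyl-3-[(phenylsulfanyl)methyl]-5-(3,4,5-trimethoxyphenyl)tetrahydrofuran | COc1ccc([C@H]2O[C@@H](c3cc(OC)c(OC)c(OC)c3)[C@H](C)[C@@H]2CSc2ccccc2)cc1OC
F5 | step 4 | 1-(3,4,5-trimethoxyphenyl)propan-1-ol (racemic) | CCC(O)c1cc(OC)c(OC)c(OC)c1
F6 | step 4 | (E)-1,2,3-trimethoxy-5-(prop-1-en-1-yl)benzene | C/C=C/c1cc(OC)c(OC)c(OC)c1
F7 | step 4 | triethyl{[(1S)-1-(3,4-dimethoxyphenyl)prop-2-en-1-yl]oxy}silane | COc1ccc([C@H](C=C)O[Si](CC)(CC)CC)cc1OC
F8 | step 4 | (S)-1-(3,4-dimethoxyphenyl)prop-2-en-1-ol | COc1ccc([C@H](C=C)O)cc1OC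
F9 | step 4 | 4-[(1S)-1-{[(1R,2S)-2-(phenylselanyl)-1-(3,4,5-trimethoxyphenyl)propyl]oxy}prop-2-en-1-yl]-1,2-dimethoxybenzene | COc1ccc([C@H](C=C)O[C@H](c2cc(OC)c(OC)c(OC)c2)[C@H](C)[Se]c2ccccc2)cc1OC
F10 | step 2 | 2-(phenylselanyl)-1-(3,4,5-trimethoxyphenyl)propan-1-ol (racemic, all four stereoisomers) | CC([Se]c1ccccc1)C(O)c1cc(OC)c(OC)c(OC)c1
F11 | step 2 | (1R)-2-(phenylselanyl)-1-(3,4,5-trimethoxyphenyl)propyl propanoate (both C2 epimers) | CCC(=O)O[C@H](c1cc(OC)c(OC)c(OC)c1)C(C)[Se]c1ccccc1
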